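**Retrosynthetic overview**

- The side-chain ester at C6–O is attached last; the α-methylene-γ-lactone comes from C8–OH and a C11–C12 hydroxyethyl arm on C7 (oxidative lactonisation, then Mannich methylenation).
- The ten-membered carbocycle is made by a Claisen ring expansion of an eight-membered cyclic ether (2-alkylidene-8-alkenyl-oxocane): C6–C7 is formed and the ring O–C4 bond is broken.
- The enabling feature is that C8(=O)–C7–C6–C5=C4 is a γ,δ-unsaturated ketone inside the ring, while C4 and C8 are also joined through C3–C2–C1–C10–C9; an oxygen bridge between C4 and C8 therefore gives an eight-membered allyl vinyl ether.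
- The oxocane comes from an eight-membered lactone (RCM of a tertiary-alkyl ester, diimide, Takai–Utimoto alkylidenation); the quaternary carbinol C4 is set by Sharpless epoxidation and C10 comes from methyl hydrogen (R)-3-methylglutarate.
- Ring order: eight-membered lactone, then oxocane bis-enol ether, then ten-membered carbocycle, then γ-lactone.

Key step: step 15

Remark: C1–C15 in the text are germacrane locants of the target (C8 = lactone O–CH, C7 = ring-fusion CH, C6 = acyloxy CH, C4=C5 = ring alkene with C15 on C4, C10 = CHMe, C11/C12/C13 = lactone carbons); PMB = 4-methoxybenzyl, TBS = tert-butyldimethylsilyl.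
Remark: the side-chain alkene is taken as drawn, with the ester carbonyl carbon and the C-4 hydroxymethyl group cis (2Z).

**Route**

Step 1
Reactants: 1 methyl hydrogen (3R)-3-methylglutarate
Product: 3 (4S)-4-methyloxan-2-one, via hydroxy acid 2 (not isolated)
Conditions: LiBH4, THF, 0 °C→rt; then 2 M HCl, rt
Reagents that add atoms: none
Why: LiBH4 reduces the ester but not the lithium carboxylate and acidification lactonises the hydroxy acid (chemoselective reduction/lactonisation), leaving the stereocentre untouched.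

Step 2
Reactants: 3 (4S)-4-methyloxan-2-one
Product: 4 (3R)-3-methyl-5-(phenylselanyl)pentanoic acid
Conditions: PhSeSePh, NaBH4, DMF, 120 °C; then aq HCl
Reagents that add atoms: diphenyl diselenide, c1ccc(cc1)[Se][Se]c1ccccc1
Why: the soft selenolate opens the δ-lactone by SN2 attack at the O–CH2 carbon (alkyl–oxygen cleavage), remote from the stereocentre.

Step 3
Reactants: 4 (3R)-3-methyl-5-(phenylselanyl)pentanoic acid
Product: 6 (3R)-3-methylpent-4-enoic acid, via selenoxide 5 (not isolated)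
Conditions: 30% H2O2, THF, 0 °C→rt; then i-Pr2NH, 50 °C
Reagents that add atoms: none
Why: oxidation to the primary selenoxide and syn-elimination (selenoxide elimination) can only give the terminal vinyl group, so the C10 stereocentre is delivered from the chiral pool.

Step 4
Reactants: 7 prop-2-yn-1-ol; 8 allylmagnesium bromide
Product: 9 2-methylidenepent-4-en-1-ol
Conditions: 8 (3 equiv), Et2O, reflux; H2O work-up
Reagents that add atoms: none
Why: alkoxide-directed allylmagnesiation of the propargylic alcohol places the allyl group on C-2 and gives the 2-substituted allylic alcohol.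

Step 5
Reactants: 9 2-methylidenepent-4-en-1-ol
Product: 10 [(2R)-2-(prop-2-en-1-yl)oxiran-2-yl]methanol
Conditions: Ti(OiPr)4 (10 mol %), D-(−)-DIPT (12 mol %), t-BuOOH, 4 Å MS, CH2Cl2, −20 °C
Reagents that add atoms: tert-butyl hydroperoxide, CC(C)(C)OO
Why: Sharpless asymmetric epoxidation of a 2-substituted allylic alcohol, in which D-(−)-tartrate should deliver oxygen to the face that gives the (R)-epoxide (the future quaternary C4) while the undirected allyl alkene is untouched.

Step 6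
Reactants: 10 [(2R)-2-(prop-2-en-1-yl)oxiran-2-yl]methanol
Product: 11 (2R)-2-[(PMB-oxy)methyl]pent-4-ene-1,2-diol
Conditions: PMBOH (5 equiv), NaH (1.2 equiv), DMF, 60 °C
Reagents that add atoms: 4-methoxybenzyl alcohol, COc1ccc(CO)cc1
Why: alkoxide opening of the 2,2-disubstituted epoxide at its CH2 terminus, where the competing Payne rearrangement is degenerate because both epoxy alkoxides lead to the same enantiomer of the diol.

Step 7
Reactants: 11 (2R)-2-[(PMB-oxy)methyl]pent-4-ene-1,2-diol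
Product: 12 (2S)-2-hydroxy-2-[(PMB-oxy)methyl]pent-4-enal
Conditions: SO3·pyridine, DMSO, i-Pr2NEt, CH2Cl2, 0 °C
Reagents that add atoms: none
Why: Parikh–Doering oxidation converts only the primary alcohol and avoids the glycol cleavage that a hypervalent-iodine oxidant could cause; the aldehyde is used at once.

Step 8
Reactants: 12 (2S)-2-hydroxy-2-[(PMB-oxy)methyl]pent-4-enal
Product: 13 (1E,3R)-1-iodo-3-[(PMB-oxy)methyl]hexa-1,5-dien-3-ol
Conditions: CrCl2, CHI3, THF/dioxane, 0 °C→rt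
Reagents that add atoms: iodoform, IC(I)I
Why: Takai iodo-olefination is E-selective for α-branched aldehydes and tolerates the free tertiary hydroxyl.

Step 9
Reactants: 6 (3R)-3-methylpent-4-enoic acid; 13 (1E,3R)-1-iodo-3-[(PMB-oxy)methyl]hexa-1,5-dien-3-ol
Product: 15 (1E,3R)-1-iodo-3-[(PMB-oxy)methyl]hexa-1,5-dien-3-yl (3R)-3-methylpent-4-enoate, via acid chloride 14 (not isolated)
Conditions: 6, (COCl)2, cat. DMF, CH2Cl2, 0 °C→rt, evaporate; then 13, DMAP, Et3N, CH2Cl2, 40 °C
Reagents that add atoms: none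
Why: DMAP-catalysed acylation by the acid chloride is forcing enough for the tertiary allylic alcohol, and the β-stereocentre of the acid cannot epimerise.

Step 10
Reactants: 15 (1E,3R)-1-iodo-3-[(PMB-oxy)methyl]hexa-1,5-dien-3-yl (3R)-3-methylpent-4-enoate
Product: 16 (4R,5Z,8R)-8-[(E)-2-iodoethenyl]-8-[(PMB-oxy)methyl]-4-methyl-3,4,7,8-tetrahydro-2H-oxocin-2-one
Conditions: Grubbs II (10 mol %), CH2Cl2 (2 mM), 40 °C
Reagents that add atoms: none
Why: ring-closing metathesis of the two terminal alkenes to the eight-membered lactone should be helped by the quaternary carbinol carbon and the weak Z-ester preference of a tert-alkyl ester; the ring enforces the Z alkene and the hindered iodoalkene is inert.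

Step 11
Reactants: 16 (4R,5Z,8R)-8-[(E)-2-iodoethenyl]-8-[(PMB-oxy)methyl]-4-methyl-3,4,7,8-tetrahydro-2H-oxocin-2-one
Product: 17 (4S,8R)-8-[(E)-2-iodoethenyl]-8-[(PMB-oxy)methyl]-4-methyloxocan-2-one
Conditions: 2-nitrobenzenesulfonohydrazide, Et3N, CH2Cl2, rt
Reagents that add atoms: none
Why: diimide reduces the strained cis-disubstituted ring alkene and should spare the iodoalkene and the PMB ether, which a metal-catalysed hydrogenation would not.

Step 12
Reactants: 18 3-(TBS-oxy)propanal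
Product: 19 tert-butyl(3,3-dibromopropoxy)dimethylsilane
Conditions: P(OPh)3, Br2, Et3N, CH2Cl2, −78 °C→rt
Reagents that add atoms: bromine, BrBr
Why: deoxygenative gem-dibromination of the aldehyde by the phosphite–bromine adduct under buffered conditions that the silyl ether should survive.

Step 13
Reactants: 17 (4S,8R)-8-[(E)-2-iodoethenyl]-8-[(PMB-oxy)methyl]-4-methyloxocan-2-one; 19 tert-butyl(3,3-dibromopropoxy)dimethylsilane
Product: 20 (2Z,4S,8R)-2-[3-(TBS-oxy)propylidene]-8-[(E)-2-iodoethenyl]-8-[(PMB-oxy)methyl]-4-methyloxocane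
Conditions: TiCl4, TMEDA, Zn, cat. PbCl2, THF, 0 °C→rt; basic work-up
Reagents that add atoms: none
Why: Takai–Utimoto alkylidenation of the ester carbonyl should give the Z enol ether (new substituent cis to the ring oxygen, away from C9H2), which is also the less strained exocyclic isomer; with no terminal alkene left, olefin–ester cyclisation cannot compete.

Step 14
Reactants: 20 (2Z,4S,8R)-2-[3-(TBS-oxy)propylidene]-8-[(E)-2-iodoethenyl]-8-[(PMB-oxy)methyl]-4-methyloxocane
Product: 21 (2Z,4S,8R)-2-[3-(TBS-oxy)propylidene]-8-[(E)-2-(PMB-oxy)ethenyl]-8-[(PMB-oxy)methyl]-4-methyloxocane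
Conditions: CuI (10 mol %), 3,4,7,8-tetramethyl-1,10-phenanthroline (20 mol %), Cs2CO3, PMBOH, toluene, 80 °C; filtration through basic alumina
Reagents that add atoms: 4-methoxybenzyl alcohol, COc1ccc(CO)cc1
Why: copper-catalysed C–O coupling of an alkenyl iodide with an alcohol proceeds with retention of the E geometry under basic conditions that keep both enol ethers intact.

Step 15
Reactants: 21 (2Z,4S,8R)-2-[3-(TBS-oxy)propylidene]-8-[(E)-2-(PMB-oxy)ethenyl]-8-[(PMB-oxy)methyl]-4-methyloxocane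
Product: 22 (2R,3R,4E,9S)-2-[2-(TBS-oxy)ethyl]-3-(PMB-oxy)-5-[(PMB-oxy)methyl]-9-methylcyclodec-4-en-1-one
Conditions: toluene (0.01 M), 2,6-di-tert-butyl-4-methylpyridine (10 mol %), 110 °C, sealed tube, base-washed glass
Reagents that add atoms: none
Why: A concerted [3,3] sigmatropic (Claisen) rearrangement of the allyl vinyl ether C7=C8–O–C4–C5=C6 forms C6–C7 and breaks the ring O–C4 bond, so the tether C9–C10–C1–C2–C3 of the oxocane becomes part of a cyclodec-4-enone (ring expansion 8→10); the closest precedent is the Claisen ring expansion of 2-methylene-6-vinyltetrahydropyrans to cyclooct-4-enones, and the 6-alkoxy group and tertiary C4 should accelerate it. The ten-membered ring is not closed by a cyclisation but arises by σ-bond reorganisation through a six-membered chair array. A boat-chair oxocane has endocyclic torsions of about −105° (C9–C8–O–C4) and +50° (C8–O–C4–C3), which are those of a chair transition state with C3 pseudo-axial and C15 pseudo-equatorial, whereas a boat array or an equatorial C3 would need an anti torsion inside the eight-membered ring. Axial C3 gives the ring-cis C4=C5 alkene (C3 cis to C6, C15 trans to C6), and the R configuration at C4 fixes the face of the chair; the Z exocyclic enol ether then places C11 axial and the E alkoxyvinyl group places OPMB equatorial, which gives the 6,7-anti pair with the configuration of the target. The step needs chair-over-boat and concerted-over-ionic selectivity: the first is secured by the ring constraint, the second by a non-polar solvent and a trace of hindered base that suppress ionisation of the donor-substituted allyl ether. C10 is a spectator.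

Step 16
Reactants: 22 (2R,3R,4E,9S)-2-[2-(TBS-oxy)ethyl]-3-(PMB-oxy)-5-[(PMB-oxy)methyl]-9-methylcyclodec-4-en-1-one
Product: 23 (1R,2S,3R,4E,9S)-2-[2-(TBS-oxy)ethyl]-3-(PMB-oxy)-5-[(PMB-oxy)methyl]-9-methylcyclodec-4-en-1-ol
Conditions: SmI2, MeOH, THF, 0 °C
Reagents that add atoms: none
Why: samarium diiodide reduction of a β-alkoxy ketone through a samarium chelate to the β-benzylic ether oxygen (Keck conditions) should give the 1,3-anti alcohol, i.e. the C8 configuration of the target, under neutral conditions that avoid epimerisation or elimination at C7/C6.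

Step 17
Reactants: 23 (1R,2S,3R,4E,9S)-2-[2-(TBS-oxy)ethyl]-3-(PMB-oxy)-5-[(PMB-oxy)methyl]-9-methylcyclodec-4-en-1-ol
Product: 24 (1R,2S,3R,4E,9S)-2-(2-hydroxyethyl)-3-(PMB-oxy)-5-[(PMB-oxy)methyl]-9-methylcyclodec-4-en-1-ol
Conditions: TBAF, AcOH, THF, rt
Reagents that add atoms: none
Why: buffered fluoride desilylation removes the only silyl ether and leaves both PMB ethers.

Step 18
Reactants: 24 (1R,2S,3R,4E,9S)-2-(2-hydroxyethyl)-3-(PMB-oxy)-5-[(PMB-oxy)methyl]-9-methylcyclodec-4-en-1-ol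
Product: 26 (3aS,4R,5E,10S,11aR)-4-(PMB-oxy)-6-[(PMB-oxy)methyl]-10-methyl-3a,4,7,8,9,10,11,11a-octahydrocyclodeca[b]furan-2(3H)-one, via lactol 25 (not isolated)
Conditions: TEMPO (20 mol %), PhI(OAc)2, CH2Cl2, rt
Reagents that add atoms: none
Why: TEMPO-mediated oxidative lactonisation of a 1,4-diol oxidises the primary alcohol, and the lactol formed with C8–OH is oxidised to the trans-fused γ-lactone; C6–O is still protected, so only the 8,12-lactone can form.

Step 19
Reactants: 26 (3aS,4R,5E,10S,11aR)-4-(PMB-oxy)-6-[(PMB-oxy)methyl]-10-methyl-3a,4,7,8,9,10,11,11a-octahydrocyclodeca[b]furan-2(3H)-one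
Product: 27 (3aS,4R,5E,10S,11aR)-3-[(dimethylamino)methyl]-4-(PMB-oxy)-6-[(PMB-oxy)methyl]-10-methyl-3a,4,7,8,9,10,11,11a-octahydrocyclodeca[b]furan-2(3H)-one
Conditions: LDA, THF, −78 °C; then Me2N=CH2 I, −78 °C→rt
Reagents that add atoms: N,N-dimethylmethyleneiminium iodide, C=[N+](C)C.[I-]
Why: Mannich reaction of the lactone enolate with Eschenmoser's salt; the enolate has no β-leaving group and the new C11 centre is removed in the next step.

Step 20
Reactants: 27 (3aS,4R,5E,10S,11aR)-3-[(dimethylamino)methyl]-4-(PMB-oxy)-6-[(PMB-oxy)methyl]-10-methyl-3a,4,7,8,9,10,11,11a-octahydrocyclodeca[b]furan-2(3H)-one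
Product: 29 (3aS,4R,5E,10S,11aR)-4-(PMB-oxy)-6-[(PMB-oxy)methyl]-10-methyl-3-methylidene-3a,4,7,8,9,10,11,11a-octahydrocyclodeca[b]furan-2(3H)-one, via ammonium iodide 28 (not isolated)
Conditions: MeI, MeOH, rt; then aq NaHCO3, CH2Cl2, rt
Reagents that add atoms: none
Why: quaternisation and mild-base E1cB elimination of trimethylamine give the α-methylene lactone.

Step 21
Reactants: 29 (3aS,4R,5E,10S,11aR)-4-(PMB-oxy)-6-[(PMB-oxy)methyl]-10-methyl-3-methylidene-3a,4,7,8,9,10,11,11a-octahydrocyclodeca[b]furan-2(3H)-one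
Product: 30 (3aR,4R,5E,10S,11aR)-4-hydroxy-6-(hydroxymethyl)-10-methyl-3-methylidene-3a,4,7,8,9,10,11,11a-octahydrocyclodeca[b]furan-2(3H)-one
Conditions: DDQ, CH2Cl2/pH 7 buffer, 0 °C→rt
Reagents that add atoms: none
Why: oxidative cleavage of both PMB ethers under neutral conditions that should not trigger translactonisation to the 6,12-lactone.

Step 22
Reactants: 30 (3aR,4R,5E,10S,11aR)-4-hydroxy-6-(hydroxymethyl)-10-methyl-3-methylidene-3a,4,7,8,9,10,11,11a-octahydrocyclodeca[b]furan-2(3H)-one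
Product: 31 (3aR,4R,5E,10S,11aR)-6-[(TBS-oxy)methyl]-4-hydroxy-10-methyl-3-methylidene-3a,4,7,8,9,10,11,11a-octahydrocyclodeca[b]furan-2(3H)-one
Conditions: TBSCl (1.1 equiv), imidazole, CH2Cl2, −20→0 °C
Reagents that add atoms: tert-butyldimethylsilyl chloride, CC(C)(C)[Si](C)(C)Cl
Why: the primary allylic C15 hydroxyl is silylated much faster than the hindered secondary C6 hydroxyl.

Step 23
Reactants: 32 but-2-yne-1,4-diol
Product: 34 (2Z)-2-iodobut-2-ene-1,4-diol, via vinylalanate 33 (not isolated)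
Conditions: Red-Al, THF, 0 °C→rt; then I2, −78→0 °C
Reagents that add atoms: iodine, II
Why: alkoxide-directed trans-hydroalumination followed by iodinolysis with retention puts H and I trans, so iodine is cis to the distal CH2OH.

Step 24
Reactants: 34 (2Z)-2-iodobut-2-ene-1,4-diol
Product: 35 (2Z)-2-iodo-1,4-bis(TBS-oxy)but-2-ene
Conditions: TBSCl, imidazole, DMF, rt
Reagents that add atoms: tert-butyldimethylsilyl chloride, CC(C)(C)[Si](C)(C)Cl
Why: standard silylation of two primary alcohols.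

Step 25
Reactants: 35 (2Z)-2-iodo-1,4-bis(TBS-oxy)but-2-ene
Product: 37 (2Z)-4-(TBS-oxy)-2-[(TBS-oxy)methyl]but-2-enoic acid, via vinyllithium 36 (not isolated)
Conditions: t-BuLi (2.1 equiv), Et2O, −78 °C; then CO2, −78 °C; aq HCl to pH 4
Reagents that add atoms: carbon dioxide, O=C=O
Why: iodine–lithium exchange and carboxylation both proceed with retention at −78 °C, where β-elimination and silyl migration of the alkenyllithium should be slow, so the carboxyl ends up cis to the C-4 silyloxymethyl group.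

Step 26
Reactants: 37 (2Z)-4-(TBS-oxy)-2-[(TBS-oxy)methyl]but-2-enoic acid; 31 (3aR,4R,5E,10S,11aR)-6-[(TBS-oxy)methyl]-4-hydroxy-10-methyl-3-methylidene-3a,4,7,8,9,10,11,11a-octahydrocyclodeca[b]furan-2(3H)-one
Product: 39 (3aS,4R,5E,10S,11aR)-6-[(TBS-oxy)methyl]-10-methyl-3-methylidene-2-oxo-2,3,3a,4,7,8,9,10,11,11a-decahydrocyclodeca[b]furan-4-yl (2Z)-4-(TBS-oxy)-2-[(TBS-oxy)methyl]but-2-enoate, via mixed anhydride 38 (not isolated)
Conditions: 37, 2,4,6-Cl3C6H2COCl, Et3N, THF, rt; then 31, DMAP (0.2 equiv), toluene, 40 °C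
Reagents that add atoms: none
Why: Yamaguchi esterification through the preformed mixed anhydride with little DMAP is the protocol used for angelate-type Z acids, because it limits Z→E isomerisation of the activated acyl group.

Step 27
Reactants: 39 (3aS,4R,5E,10S,11aR)-6-[(TBS-oxy)methyl]-10-methyl-3-methylidene-2-oxo-2,3,3a,4,7,8,9,10,11,11a-decahydrocyclodeca[b]furan-4-yl (2Z)-4-(TBS-oxy)-2-[(TBS-oxy)methyl]but-2-enoate
Product: 40 (3aS,4R,5E,10S,11aR)-6-(hydroxymethyl)-10-methyl-3-methylidene-2-oxo-2,3,3a,4,7,8,9,10,11,11a-decahydrocyclodeca[b]furan-4-yl (2Z)-4-hydroxy-2-(hydroxymethyl)but-2-enoate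
Conditions: HF·pyridine, pyridine, THF, 0 °C→rt
Reagents that add atoms: none
Why: buffered fluoride removes the three primary silyl ethers under near-neutral conditions that should not lactonise the Z-γ-hydroxy enoate or add to the α-methylene lactone.

**Compound list**

1 | methyl hydrogen (3R)-3-methylglutarate | OC(=O)C[C@@H](C)CC(=O)OC | starting material
2 | (3S)-5-hydroxy-3-methylpentanoic acid (formed as its lithium salt) | OC(=O)C[C@@H](C)CCO | intermediate
3 | (4S)-4-methyloxan-2-one | O=C1C[C@@H](C)CCO1 | intermediate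
4 | (3R)-3-methyl-5-(phenylselanyl)pentanoic acid | OC(=O)C[C@@H](C)CC[Se]c1ccccc1 | intermediate
5 | (3R)-3-methyl-5-(phenylseleninyl)pentanoic acid | OC(=O)C[C@@H](C)CC[Se](=O)c1ccccc1 | intermediate
6 | (3R)-3-methylpent-4-enoic acid | OC(=O)C[C@@H](C)C=C | intermediate
7 | prop-2-yn-1-ol | C#CCO | starting material
8 | allylmagnesium bromide | C=CC[Mg]Br | starting material
9 | 2-methylidenepent-4-en-1-ol | C=CCC(=C)CO | intermediate
10 | [(2R)-2-(prop-2-en-1-yl)oxiran-2-yl]methanol | C=CC[C@@]1(CO)CO1 | intermediate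
11 | (2R)-2-{[(4-methoxybenzyl)oxy]methyl}pent-4-ene-1,2-diol | C=CC[C@@](O)(CO)COCc1ccc(OC)cc1 | intermediate
12 | (2S)-2-hydroxy-2-{[(4-methoxybenzyl)oxy]methyl}pent-4-enal | C=CC[C@@](O)(C=O)COCc1ccc(OC)cc1 | intermediate
13 | (1E,3R)-1-iodo-3-{[(4-methoxybenzyl)oxy]methyl}hexa-1,5-dien-3-ol | C=CC[C@@](O)(/C=C/I)COCc1ccc(OC)cc1 | intermediate
14 | (3R)-3-methylpent-4-enoyl chloride | C=C[C@H](C)CC(Cl)=O | intermediate
15 | (1E,3R)-1-iodo-3-{[(4-methoxybenzyl)oxy]methyl}hexa-1,5-dien-3-yl (3R)-3-methylpent-4-enoate | C=CC[C@@](OC(=O)C[C@@H](C)C=C)(/C=C/I)COCc1ccc(OC)cc1 | intermediate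
16 | (4R,5Z,8R)-8-[(E)-2-iodoethenyl]-8-{[(4-methoxybenzyl)oxy]methyl}-4-methyl-3,4,7,8-tetrahydro-2H-oxocin-2-one | C[C@H]1/C=C\C[C@](COCc2ccc(OC)cc2)(/C=C/I)OC(=O)C1 | intermediate
17 | (4S,8R)-8-[(E)-2-iodoethenyl]-8-{[(4-methoxybenzyl)oxy]methyl}-4-methyloxocan-2-one | C[C@H]1CCC[C@](COCc2ccc(OC)cc2)(/C=C/I)OC(=O)C1 | intermediate
18 | 3-[(tert-butyldimethylsilyl)oxy]propanal | O=CCCO[Si](C)(C)C(C)(C)C | starting material
19 | tert-butyl(3,3-dibromopropoxy)dimethylsilane | BrC(Br)CCO[Si](C)(C)C(C)(C)C | intermediate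
20 | (2Z,4S,8R)-2-{3-[(tert-butyldimethylsilyl)oxy]propylidene}-8-[(E)-2-iodoethenyl]-8-{[(4-methoxybenzyl)oxy]methyl}-4-methyloxocane | C[C@H]1CCC[C@](COCc2ccc(OC)cc2)(/C=C/I)O/C(=C\CCO[Si](C)(C)C(C)(C)C)C1 | intermediate
21 | (2Z,4S,8R)-2-{3-[(tert-butyldimethylsilyl)oxy]propylidene}-8-{(E)-2-[(4-methoxybenzyl)oxy]ethenyl}-8-{[(4-methoxybenzyl)oxy]methyl}-4-methyloxocane | C[C@H]1CCC[C@](COCc2ccc(OC)cc2)(/C=C/OCc2ccc(OC)cc2)O/C(=C\CCO[Si](C)(C)C(C)(C)C)C1 | intermediate
22 | (2R,3R,4E,9S)-2-{2-[(tert-butyldimethylsilyl)oxy]ethyl}-3-[(4-methoxybenzyl)oxy]-5-{[(4-methoxybenzyl)oxy]methyl}-9-methylcyclodec-4-en-1-one | O=C1C[C@@H](C)CCC/C(COCc2ccc(OC)cc2)=C\[C@@H](OCc2ccc(OC)cc2)[C@H]1CCO[Si](C)(C)C(C)(C)C | intermediate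
23 | (1R,2S,3R,4E,9S)-2-{2-[(tert-butyldimethylsilyl)oxy]ethyl}-3-[(4-methoxybenzyl)oxy]-5-{[(4-methoxybenzyl)oxy]methyl}-9-methylcyclodec-4-en-1-ol | O[C@@H]1C[C@@H](C)CCC/C(COCc2ccc(OC)cc2)=C\[C@@H](OCc2ccc(OC)cc2)[C@H]1CCO[Si](C)(C)C(C)(C)C | intermediate
24 | (1R,2S,3R,4E,9S)-2-(2-hydroxyethyl)-3-[(4-methoxybenzyl)oxy]-5-{[(4-methoxybenzyl)oxy]methyl}-9-methylcyclodec-4-en-1-ol | O[C@@H]1C[C@@H](C)CCC/C(COCc2ccc(OC)cc2)=C\[C@@H](OCc2ccc(OC)cc2)[C@H]1CCO | intermediate
25 | (3aS,4R,5E,10S,11aR)-4-[(4-methoxybenzyl)oxy]-6-{[(4-methoxybenzyl)oxy]methyl}-10-methyl-2,3,3a,4,7,8,9,10,11,11a-decahydrocyclodeca[b]furan-2-ol (lactol, C2 epimers) | OC1O[C@@H]2C[C@@H](C)CCC/C(COCc3ccc(OC)cc3)=C\[C@@H](OCc3ccc(OC)cc3)[C@H]2C1 | intermediate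
26 | (3aS,4R,5E,10S,11aR)-4-[(4-methoxybenzyl)oxy]-6-{[(4-methoxybenzyl)oxy]methyl}-10-methyl-3a,4,7,8,9,10,11,11a-octahydrocyclodeca[b]furan-2(3H)-one | O=C1O[C@@H]2C[C@@H](C)CCC/C(COCc3ccc(OC)cc3)=C\[C@@H](OCc3ccc(OC)cc3)[C@H]2C1 | intermediate
27 | 3-[(dimethylamino)methyl] derivative of 26 (C3 epimers) | O=C1O[C@@H]2C[C@@H](C)CCC/C(COCc3ccc(OC)cc3)=C\[C@@H](OCc3ccc(OC)cc3)[C@H]2C1CN(C)C | intermediate
28 | trimethylammonium iodide of 27 | O=C1O[C@@H]2C[C@@H](C)CCC/C(COCc3ccc(OC)cc3)=C\[C@@H](OCc3ccc(OC)cc3)[C@H]2C1C[N+](C)(C)C.[I-] | intermediate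
29 | (3aS,4R,5E,10S,11aR)-4-[(4-methoxybenzyl)oxy]-6-{[(4-methoxybenzyl)oxy]methyl}-10-methyl-3-methylidene-3a,4,7,8,9,10,11,11a-octahydrocyclodeca[b]furan-2(3H)-one | C=C1C(=O)O[C@@H]2C[C@@H](C)CCC/C(COCc3ccc(OC)cc3)=C\[C@@H](OCc3ccc(OC)cc3)[C@@H]12 | intermediate
30 | (3aR,4R,5E,10S,11aR)-4-hydroxy-6-(hydroxymethyl)-10-methyl-3-methylidene-3a,4,7,8,9,10,11,11a-octahydrocyclodeca[b]furan-2(3H)-one | C=C1C(=O)O[C@@H]2C[C@@H](C)CCC/C(CO)=C\[C@@H](O)[C@@H]12 | intermediate
31 | (3aR,4R,5E,10S,11aR)-6-{[(tert-butyldimethylsilyl)oxy]methyl}-4-hydroxy-10-methyl-3-methylidene-3a,4,7,8,9,10,11,11a-octahydrocyclodeca[b]furan-2(3H)-one | C=C1C(=O)O[C@@H]2C[C@@H](C)CCC/C(CO[Si](C)(C)C(C)(C)C)=C\[C@@H](O)[C@@H]12 | intermediate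
32 | but-2-yne-1,4-diol | OCC#CCO | starting material
33 | sodium bis(2-methoxyethoxy) oxa-aluminacyclopentene (vinylalanate; second hydroxyl drawn unbound) | [Na+].COCCO[Al-]1(OCCOC)OC/C=C1/CO | intermediate
34 | (2Z)-2-iodobut-2-ene-1,4-diol | I/C(CO)=C\CO | intermediate
35 | (2Z)-2-iodo-1,4-bis[(tert-butyldimethylsilyl)oxy]but-2-ene | I/C(CO[Si](C)(C)C(C)(C)C)=C\CO[Si](C)(C)C(C)(C)C | intermediate
36 | (2E)-1,4-bis[(tert-butyldimethylsilyl)oxy]but-2-en-2-yllithium (Li in the place of I) | [Li]/C(CO[Si](C)(C)C(C)(C)C)=C\CO[Si](C)(C)C(C)(C)C | intermediate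
37 | (2Z)-4-[(tert-butyldimethylsilyl)oxy]-2-{[(tert-butyldimethylsilyl)oxy]methyl}but-2-enoic acid | OC(=O)/C(CO[Si](C)(C)C(C)(C)C)=C\CO[Si](C)(C)C(C)(C)C | intermediate
38 | mixed anhydride of 37 with 2,4,6-trichlorobenzoic acid | O=C(OC(=O)c1c(Cl)cc(Cl)cc1Cl)/C(CO[Si](C)(C)C(C)(C)C)=C\CO[Si](C)(C)C(C)(C)C | intermediate
39 | tris-TBS ether of the target (C15–OTBS and both side-chain hydroxyls as TBS ethers) | C=C1C(=O)O[C@@H]2C[C@@H](C)CCC/C(CO[Si](C)(C)C(C)(C)C)=C\[C@@H](OC(=O)/C(=C\CO[Si](C)(C)C(C)(C)C)CO[Si](C)(C)C(C)(C)C)[C@@H]12 | intermediate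
40 | (3aS,4R,5E,10S,11aR)-6-(hydroxymethyl)-10-methyl-3-methylidene-2-oxo-2,3,3a,4,7,8,9,10,11,11a-decahydrocyclodeca[b]furan-4-yl (2Z)-4-hydroxy-2-(hydroxymethyl)but-2-enoate | C=C1C(=O)O[C@@H]2C[C@@H](C)CCC/C(CO)=C\[C@@H](OC(=O)/C(=C\CO)CO)[C@@H]12 | target

**Step count**

Total: 27 steps. Longest linear sequence: 20 steps (from 7 through steps 4–11, 13–22, 26 and 27).

**Steps most likely to fail**

1. Step 15 (Claisen ring expansion). The O–C4 bond may ionise to an alkoxyallyl cation/enolate pair, because C4 is tertiary and C6 carries a donor; this would give [1,3] recombination, loss of PMBOH or erosion of the chair control at C6/C7. The fallback removes the donor. It sets out from 20: Miyaura borylation (PdCl2(PPh3)2, B2pin2, KOPh, toluene, 50 °C) should give the (E)-alkenylboronate F1. Thermal rearrangement of F1 in toluene at 110–130 °C (boron-substituted allyl systems are known to undergo chair-controlled [3,3] shifts) should give the allylboronate ketone F2, with boron in the position of the C6 oxygen. F2 is oxidised without isolation (NaBO3·4H2O, THF/H2O, retention) to the β-hydroxy ketone F3. PMB ether formation under neutral conditions (2-(4-methoxybenzyloxy)-4-methylquinoline, MeOTf) returns to 22.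

2. Step 13 (alkylidenation of the lactone). The hindered lactone carbonyl may react incompletely, the C–I bond may be reduced by low-valent Ti/Zn, and the Z selectivity may erode. The fallback is a modified Julia olefination of the lactone. It sets out from 17: addition of lithiated 2-{[3-(TBS-oxy)propyl]sulfonyl}-1,3-benzothiazole (LiHMDS, THF, −78 °C) should give the lactol adduct F4. Treatment with DBU (THF, rt; Smiles rearrangement with loss of SO2 and benzothiazolone) should give 20 together with its E isomer, which is removed on basic alumina.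

3. Step 16 (reduction at C8). Facial selectivity may be poor in the conformationally mobile ten-membered ketone, where the α-stereocentre and the β-alkoxy group can oppose each other. The fallback sets the centre by inversion. It sets out from 22: chelation-controlled reduction (LiAlH4, LiI, Et2O, −78 °C) should give the 1,3-syn C8 epimer F5. Mitsunobu inversion (4-nitrobenzoic acid, PPh3, DIAD, toluene) should give the 4-nitrobenzoate F6 with the required C8 configuration, and methanolysis (K2CO3, MeOH) returns to 23.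

**Further compounds**

F1 | step 15 | (2Z,4S,8R)-2-[3-(TBS-oxy)propylidene]-8-[(PMB-oxy)methyl]-4-methyl-8-[(E)-2-(4,4,5,5-tetramethyl-1,3,2-dioxaborolan-2-yl)ethenyl]oxocane | C[C@H]1CCC[C@](COCc2ccc(OC)cc2)(/C=C/B2OC(C)(C)C(C)(C)O2)O/C(=C\CCO[Si](C)(C)C(C)(C)C)C1
F2 | step 15 | cyclodec-4-en-1-one as 22 with a 4,4,5,5-tetramethyl-1,3,2-dioxaborolan-2-yl group in place of the C3 PMB-oxy group | O=C1C[C@@H](C)CCC/C(COCc2ccc(OC)cc2)=C\[C@@H](B2OC(C)(C)C(C)(C)O2)[C@H]1CCO[Si](C)(C)C(C)(C)C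
F3 | step 15 | cyclodec-4-en-1-one as 22 with a free hydroxyl in place of the C3 PMB-oxy group (β-hydroxy ketone) | O=C1C[C@@H](C)CCC/C(COCc2ccc(OC)cc2)=C\[C@@H](O)[C@H]1CCO[Si](C)(C)C(C)(C)C
F4 | step 13 | (4S,8R)-2-[1-(1,3-benzothiazol-2-ylsulfonyl)-3-(TBS-oxy)propyl]-8-[(E)-2-iodoethenyl]-8-[(PMB-oxy)methyl]-4-methyloxocan-2-ol (epimers at the two new centres) | C[C@H]1CCC[C@](COCc2ccc(OC)cc2)(/C=C/I)OC(O)(C(CCO[Si](C)(C)C(C)(C)C)S(=O)(=O)c2nc3ccccc3s2)C1
F5 | step 16 | (1S,2S,3R,4E,9S)-2-[2-(TBS-oxy)ethyl]-3-(PMB-oxy)-5-[(PMB-oxy)methyl]-9-methylcyclodec-4-en-1-ol (C1 epimer of 23) | O[C@H]1C[C@@H](C)CCC/C(COCc2ccc(OC)cc2)=C\[C@@H](OCc2ccc(OC)cc2)[C@H]1CCO[Si](C)(C)C(C)(C)C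
F6 | step 16 | 4-nitrobenzoate of 23 | O=C(O[C@@H]1C[C@@H](C)CCC/C(COCc2ccc(OC)cc2)=C\[C@@H](OCc2ccc(OC)cc2)[C@H]1CCO[Si](C)(C)C(C)(C)C)c1ccc([N+](=O)[O-])cc1
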